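L is the partner X must meet first, so the rate to integrate is X + L → J, with the way back set aside for now.

| flask | X | L | E | remark | time |
|---|---|---|---|---|---|
| Friday's | 0.10 M | 0.51 equiv | 0.030 M | run made earlier |  |
| Tuesday's | 0.10 M | 0.87 equiv | 0.030 M | run made earlier |  |
| Monday's | 0.10 M | 1.6 equiv | 0.030 M | run made earlier |  |
| delta | 0.10 M | 0.500 equiv | 0.0300 M |  | 8.0 h |
| zeta | 0.10 M | 1.50 equiv | 0.0300 M |  | 8.0 h |

| run | time / h | X / % | G / % | Z / % | J / % |
|---|---|---|---|---|---|
| Friday's | 0.833 | 82.3 | 13.7 | 0.8 | 3.6 |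
| Friday's | 1.50 | 74.9 | 21.1 | 1.6 | 2.0 |
| Friday's | 2.50 | 66.6 | 28.5 | 2.6 | 0.7 |
| Friday's | 3.00 | 63.8 | 31.4 | 2.9 | 1.1 |
| Friday's | 4.00 | 59.3 | 34.4 | 4.3 | 1.7 |
| Tuesday's | 0.333 | 85.8 | 7.9 | 0.9 | 4.6 |
| Tuesday's | 0.667 | 75.7 | 17.5 | 2.9 | 3.7 |
| Tuesday's | 1.00 | 68.4 | 24.8 | 2.6 | 3.0 |
| Tuesday's | 2.00 | 53.3 | 39.0 | 4.3 | 2.6 |
| Tuesday's | 4.00 | 38.2 | 51.1 | 7.1 | 3.2 |
| Monday's | 0.333 | 75.4 | 14.8 | 0.8 | 8.7 |
| Monday's | 1.00 | 48.5 | 41.5 | 4.3 | 5.5 |
| Monday's | 2.00 | 28.6 | 59.2 | 6.1 | 3.3 |
| Monday's | 3.00 | 19.1 | 69.7 | 8.0 | 3.3 |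
| Monday's | 4.00 | 14.1 | 72.6 | 8.2 | 1.9 |

(readings scatter by 0.5 percentage points)

- steps under discussion: X + L <-> J; J <-> G; E + J -> Z; J -> Q

- which of these there is most of at the end, counted by the X in it, delta (X / J / G / Z)
- which of these there is most of at the end, counted by the X in it, zeta (X / J / G / Z)
- the largest of these amounts at the end, in percent of the X charged, delta
- the largest of these amounts at the end, in percent of the X charged, zeta

Count everything as fractions of the X charge: x of X left, y of L left, b of L charged. Each pairing removes one of each, so y − x stays at b − 1. The second-order law then integrates to a straight line: ln(y/x) = ln(b) + κ(b − 1)t.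

The last readings give κ as 0.550 h⁻¹ on Friday's run, 0.532 h⁻¹ on Tuesday's and 0.496 h⁻¹ on Monday's. Their mean, 0.526 h⁻¹, is the pairing number: the rate constant of X + L times the X charge. Solved for x, the line reads x = (b − 1)/(b·exp(κ(b − 1)t) − 1).

In delta this gives x = 53.3% at 8.0 h. L is the limiting reagent there, with y at 3.25% of the X charge, far less than x. The X that has reacted comes to 46.7%, less than what remains, so X holds most.

In zeta x = 4.43%. Monday's run, the nearest in L, has 84.5% of its reacted X as G at 4.00 h, which would put G in zeta at 80.8%.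

That share is the weak link, because it is read at half the time. Monday's Z is still rising, from 6.1% to 8.2% over its last two hours. Carried on at that pace to 8.0 h and taken over as an estimate for zeta, Z gains 4.2 percentage points and reaches 12.4%. Starting from Monday's last readings, G in zeta is reckoned to take what X still loses and to give up that gain, which puts it at 78.1%, ahead of Z and X.

The forecast, with “X falls to about 1%” in zeta, gives X at 53.5% for delta and G at 82% for zeta, above the G reckoned here.

The flask gives X at 54.4% in delta and G at 75.8% in zeta.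

    X + L ⇌ J (K = 11.0 L mol⁻¹, k = 5.90 L mol⁻¹ h⁻¹)
    J ⇌ G (K = 30.0, k = 7.00 h⁻¹)
    E + J → Z (k = 20.0 L mol⁻¹ h⁻¹)
    J → Q (k = 0.0770 h⁻¹)

Neither flask is at rest at 8.0 h. At ten times the time, the pairing number puts X in delta at 50.0%, and the computed delta has 51.1%, down from 54.4%. G falls by more than X in delta, from 36.6% to 19.4%, and in zeta it falls from 75.8% to 52.9%. Z meanwhile climbs to 23.2% in delta and 29.0% in zeta.

Take zeta with 0.380 equiv of L instead. The pairing number gives x = 63.8%, more than the 36.2% reacted, so X should hold most. In the computed flask X holds most, at 64.6%, with G at 28.3%.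

(Readings and results are calculated for an exercise, noise included.)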